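**Retrosynthetic overview**

1. The three phenol/alcohol groups are carried as MOM ethers and the C4 ketone as a spiro-1,3-dithiane; both are removed in the last two steps.
2. Ring C is cut at C3–C4 and at O1–C8a: a ring A 2-lithio-1,3-dithiane (C4, with fluorine on C8a) and a ring B (R)-oxirane (O1–C2–C3). Epoxide opening makes C3–C4 and releases O1 as an alkoxide, which adds to an aryne C8≡C8a generated in the same flask.
3. Enabling feature: ring C hangs on two adjacent carbons of ring A (C4 on C4a, O1 on C8a), and C8–H lies between C8a and the oxygen-bearing C7. C8–H is therefore the most acidic ring A proton, the aryne forms exactly at C8≡C8a, and the three-atom tether C4–C3–C2 can deliver O1 only to C8a. C2 is a benzylic carbinol carbon and can be carried as a terminal epoxide.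
4. Ring B fragment: pyran ring by propargyl ether Claisen rearrangement/electrocyclisation, C3'' by Jacobsen epoxidation and hydrogenolysis, C2 by asymmetric transfer hydrogenation of an alpha-chloro ketone.
5. Order of ring formation: pyran ring on ring B (step 3), oxirane (step 8), dithiane (step 9), ring C (step 11); both benzene rings are bought.

Key step: step 11

Remark (assumptions): compounds 1, 2 and 13 are taken as commercial. Locants O1, C2, C3, C4, C4a, C5–C8, C8a refer to the chroman-4-one (rings A and C); double-primed locants refer to the pyran ring fused to ring B. In steps 3–8 the chroman of the ring B fragment is numbered on its own (O1, C2, C3, C4, C4a, C5–C8, C8a).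

**Route**

Step 1
Reactants: 1 3',4'-dihydroxyacetophenone; 2 3-chloro-3-methylbut-1-yne
Product: 3 1-[3-hydroxy-4-(2-methylbut-3-yn-2-yloxy)phenyl]ethan-1-one
Conditions: K2CO3 (1.1 equiv), KI (cat.), DMF, 60 °C, N2
Reagents that add atoms: none
Why: Williamson-type O-alkylation in which the 4-OH, para to the acetyl group and so the more acidic phenol, should be the one alkylated when about one equivalent of base is used, as in the known regioselective 4-O-alkylation of 3,4-dihydroxyaryl carbonyl compounds.

Step 2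
Reactants: 3 1-[3-hydroxy-4-(2-methylbut-3-yn-2-yloxy)phenyl]ethan-1-one
Product: 4 1-[3-(methoxymethoxy)-4-(2-methylbut-3-yn-2-yloxy)phenyl]ethan-1-one
Conditions: MOMCl, iPr2NEt, CH2Cl2, 0 °C → rt
Reagents that add atoms: chloromethyl methyl ether (MOMCl), COCCl
Why: Standard MOM ether formation on the remaining phenol gives a group that should withstand the later amide and organolithium bases and is removed by acid at the end.

Step 3
Reactants: 4 1-[3-(methoxymethoxy)-4-(2-methylbut-3-yn-2-yloxy)phenyl]ethan-1-one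
Product: 5 1-[8-(methoxymethoxy)-2,2-dimethyl-2H-chromen-6-yl]ethan-1-one
Conditions: PhNEt2, 190 °C
Reagents that add atoms: none
Why: Aryl propargyl ether Claisen rearrangement followed by 1,5-hydrogen shift and oxa-6π-electrocyclisation is the standard route to 2,2-dimethyl-2H-chromenes, and only one ortho position of the arene is free, so a single regioisomer should form.

Step 4
Reactants: 5 1-[8-(methoxymethoxy)-2,2-dimethyl-2H-chromen-6-yl]ethan-1-one
Product: 6 (3S,4S)-6-acetyl-3,4-epoxy-8-(methoxymethoxy)-2,2-dimethylchromane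
Conditions: chloro[(S,S)-N,N'-bis(3,5-di-tert-butylsalicylidene)cyclohexane-1,2-diaminato]manganese (trivalent manganese, (S,S)-Jacobsen catalyst, 5 mol%), NMO, mCPBA, CH2Cl2, −78 °C
Reagents that add atoms: 3-chloroperbenzoic acid (mCPBA), OOC(=O)c1cccc(Cl)c1
Why: Jacobsen–Katsuki epoxidation, for which 2,2-dimethylchromenes are among the best substrates, should give the (3S,4S)-epoxide under control of the (S,S)-catalyst and so fixes the future C3'' stereocentre; the anhydrous low-temperature protocol avoids hypochlorite, which could attack the methyl ketone.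

Step 5
Reactants: 6 (3S,4S)-6-acetyl-3,4-epoxy-8-(methoxymethoxy)-2,2-dimethylchromane
Product: 7 1-[(3S)-3-hydroxy-8-(methoxymethoxy)-2,2-dimethyl-3,4-dihydro-2H-chromen-6-yl]ethan-1-one
Conditions: H2 (1 atm), 10% Pd/C, EtOAc, rt
Reagents that add atoms: none
Why: Palladium-catalysed hydrogenolysis cleaves the benzylic C4–O bond of the epoxide, leaves the C3–O bond and its (S) configuration untouched, and should be much faster than reduction of the electron-rich aryl ketone.

Step 6
Reactants: 7 1-[(3S)-3-hydroxy-8-(methoxymethoxy)-2,2-dimethyl-3,4-dihydro-2H-chromen-6-yl]ethan-1-one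
Product: 8 1-[(3S)-3,8-bis(methoxymethoxy)-2,2-dimethyl-3,4-dihydro-2H-chromen-6-yl]ethan-1-one
Conditions: MOMCl, iPr2NEt, Bu4NI (cat.), CH2Cl2, 40 °C
Reagents that add atoms: chloromethyl methyl ether (MOMCl), COCCl
Why: MOM ether formation on the hindered secondary alcohol under standard forcing conditions puts the same acid-labile group on every oxygen and needs no base that would enolise the ketone.

Step 7
Reactants: 8 1-[(3S)-3,8-bis(methoxymethoxy)-2,2-dimethyl-3,4-dihydro-2H-chromen-6-yl]ethan-1-one
Product: 10 2-chloro-1-[(3S)-3,8-bis(methoxymethoxy)-2,2-dimethyl-3,4-dihydro-2H-chromen-6-yl]ethan-1-one, via trimethylsilyl enol ether 9 (not isolated)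
Conditions: LiHMDS, TMSCl, THF, −78 → 0 °C; then NCS, THF, 0 °C
Reagents that add atoms: N-chlorosuccinimide (NCS), O=C1CCC(=O)N1Cl
Why: Enolisation of the methyl ketone, trapping as the silyl enol ether and electrophilic chlorination with NCS is the standard regiocontrolled route to an alpha-chloro ketone and avoids chlorination of the electron-rich ring.

Step 8
Reactants: 10 2-chloro-1-[(3S)-3,8-bis(methoxymethoxy)-2,2-dimethyl-3,4-dihydro-2H-chromen-6-yl]ethan-1-one
Product: 12 (3S)-3,8-bis(methoxymethoxy)-2,2-dimethyl-6-[(2R)-oxiran-2-yl]-3,4-dihydro-2H-chromene, via (R)-chlorohydrin 11 (not isolated)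
Conditions: Cp*RhCl[(S,S)-TsDPEN] (cat.), HCO2H/Et3N (5:2), EtOAc, rt; then K2CO3, MeOH, 0 °C → rt
Reagents that add atoms: none
Why: Noyori–Ikariya asymmetric transfer hydrogenation of an alpha-chloro aryl ketone under catalyst control (the (S,S) catalyst, which reduces acetophenone to the (S)-alcohol, should here give the (R)-chlorohydrin because CH2Cl outranks aryl), followed by intramolecular Williamson closure that does not touch the stereocentre and so gives the (R)-oxirane.

Step 9
Reactants: 13 2-fluoro-4-hydroxybenzaldehyde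
Product: 14 4-(1,3-dithian-2-yl)-3-fluorophenol
Conditions: HS(CH2)3SH, BF3·OEt2 (cat.), CH2Cl2, 0 °C → rt
Reagents that add atoms: propane-1,3-dithiol, SCCCS
Why: Lewis acid promoted dithioacetalisation of the aldehyde gives the 1,3-dithiane that serves as the C4 acyl anion equivalent (Corey–Seebach umpolung).

Step 10
Reactants: 14 4-(1,3-dithian-2-yl)-3-fluorophenol
Product: 15 2-[2-fluoro-4-(methoxymethoxy)phenyl]-1,3-dithiane
Conditions: MOMCl, iPr2NEt, CH2Cl2, 0 °C → rt
Reagents that add atoms: chloromethyl methyl ether (MOMCl), COCCl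
Why: Standard MOM protection of the phenol, done after the dithiane because the Lewis acid of step 9 would cleave a MOM ether.

Step 11
Reactants: 15 2-[2-fluoro-4-(methoxymethoxy)phenyl]-1,3-dithiane; 12 (3S)-3,8-bis(methoxymethoxy)-2,2-dimethyl-6-[(2R)-oxiran-2-yl]-3,4-dihydro-2H-chromene
Product: 19 (2S)-2-[(3S)-3,8-bis(methoxymethoxy)-2,2-dimethyl-3,4-dihydro-2H-chromen-6-yl]-7-(methoxymethoxy)-2,3-dihydrospiro[chromene-4,2'-[1,3]dithiane], via lithiated dithiane 16 (not isolated), via lithium alkoxide 17 (not isolated), via aryne 18 (not isolated)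
Conditions: 15 (1.2 equiv), n-BuLi, THF, −78 °C; 12, −78 → 0 °C; then LiTMP (preformed, 2.5 equiv), −78 °C → rt; aq. NH4Cl
Reagents that add atoms: none
Why: Proposed new method: a one-flask anion relay is proposed in which the 2-lithio-1,3-dithiane 16 (a Corey–Seebach acyl anion equivalent for C4) opens oxirane 12 by SN2 attack at its unsubstituted CH2 (forming C3–C4) and thereby releases the C2 oxygen as lithium alkoxide 17, after which LiTMP removes the ring A proton at C8 (the most acidic one, flanked by the C8a fluorine and the C7 acetal oxygen), loss of LiF gives aryne 18 (C8≡C8a), the tethered alkoxide adds at C8a (forming O1–C8a) and the resulting C8 aryllithium is protonated. The closest known reaction types are the alkylation of 2-aryl-2-lithio-1,3-dithianes with terminal epoxides and the benzyne cyclisation of tethered alkoxides onto arynes made by ortho-lithiation of aryl fluorides; only their coupling in one flask is new. Ring C closes in a 6-exo-dig sense, O1 attacking the aryne carbon C8a while C8 stays outside the new ring. No stereocentre is created: C2 keeps the configuration of 12 because its C–O bond is never broken, and the spiro-dithiane, a ring that is not in the target, removes the C4 carbonyl that would otherwise open retro-aldol cleavage or beta-elimination of the beta-alkoxide under these strongly basic conditions. The step needs terminal regioselectivity in the epoxide opening, which the bulk of the tertiary dithiane anion and the SN2 conditions should secure, and addition at C8a and not at C8 of the aryne, which is secured both by the three-atom tether (attack at C8 would need a bridged ring) and by the C7 alkoxy group, which polarises a 3-alkoxyaryne toward attack at the carbon remote from it.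

Step 12
Reactants: 19 (2S)-2-[(3S)-3,8-bis(methoxymethoxy)-2,2-dimethyl-3,4-dihydro-2H-chromen-6-yl]-7-(methoxymethoxy)-2,3-dihydrospiro[chromene-4,2'-[1,3]dithiane]
Product: 20 (2S)-2-[(3S)-3,8-bis(methoxymethoxy)-2,2-dimethyl-3,4-dihydro-2H-chromen-6-yl]-7-(methoxymethoxy)-2,3-dihydro-4H-chromen-4-one
Conditions: MeI, CaCO3, MeCN/H2O (9:1), 45 °C
Reagents that add atoms: water, O
Why: Alkylative hydrolysis of the dithioketal (S-methylation, opening to a thionium ion stabilised by ring A, attack of water) under buffered, non-oxidising conditions should unveil the C4 ketone without touching the MOM ethers or the base-sensitive C2 stereocentre.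

Step 13
Reactants: 20 (2S)-2-[(3S)-3,8-bis(methoxymethoxy)-2,2-dimethyl-3,4-dihydro-2H-chromen-6-yl]-7-(methoxymethoxy)-2,3-dihydro-4H-chromen-4-one
Product: 21 (2S)-2-[(3S)-3,8-dihydroxy-2,2-dimethyl-3,4-dihydro-2H-chromen-6-yl]-7-hydroxy-2,3-dihydro-4H-chromen-4-one
Conditions: HCl (3 M aq.), MeOH/THF, 40 °C
Reagents that add atoms: none
Why: Acid-catalysed methanolysis of the three MOM acetals, under conditions that chroman-4-ones and the tertiary aryl ether of ring B should tolerate and that avoid the base-induced ring opening that would scramble C2, gives the target.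

**Compound list**

1 | 3',4'-dihydroxyacetophenone | CC(=O)c1ccc(O)c(O)c1 | starting material
2 | 3-chloro-3-methylbut-1-yne | CC(C)(Cl)C#C | starting material
3 | 1-[3-hydroxy-4-(2-methylbut-3-yn-2-yloxy)phenyl]ethan-1-one | CC(=O)c1ccc(OC(C)(C)C#C)c(O)c1 | intermediate
4 | 1-[3-(methoxymethoxy)-4-(2-methylbut-3-yn-2-yloxy)phenyl]ethan-1-one | CC(=O)c1ccc(OC(C)(C)C#C)c(OCOC)c1 | intermediate
5 | 1-[8-(methoxymethoxy)-2,2-dimethyl-2H-chromen-6-yl]ethan-1-one | CC(=O)c1cc(OCOC)c2OC(C)(C)C=Cc2c1 | intermediate
6 | (3S,4S)-6-acetyl-3,4-epoxy-8-(methoxymethoxy)-2,2-dimethylchromane | CC(=O)c1cc(OCOC)c2OC(C)(C)[C@H]3O[C@H]3c2c1 | intermediate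
7 | 1-[(3S)-3-hydroxy-8-(methoxymethoxy)-2,2-dimethyl-3,4-dihydro-2H-chromen-6-yl]ethan-1-one | CC(=O)c1cc(OCOC)c2OC(C)(C)[C@@H](O)Cc2c1 | intermediate
8 | 1-[(3S)-3,8-bis(methoxymethoxy)-2,2-dimethyl-3,4-dihydro-2H-chromen-6-yl]ethan-1-one | CC(=O)c1cc(OCOC)c2OC(C)(C)[C@@H](OCOC)Cc2c1 | intermediate
9 | trimethylsilyl enol ether of 8 | C=C(O[Si](C)(C)C)c1cc(OCOC)c2OC(C)(C)[C@@H](OCOC)Cc2c1 | intermediate
10 | 2-chloro-1-[(3S)-3,8-bis(methoxymethoxy)-2,2-dimethyl-3,4-dihydro-2H-chromen-6-yl]ethan-1-one | ClCC(=O)c1cc(OCOC)c2OC(C)(C)[C@@H](OCOC)Cc2c1 | intermediate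
11 | (1R)-2-chloro-1-[(3S)-3,8-bis(methoxymethoxy)-2,2-dimethyl-3,4-dihydro-2H-chromen-6-yl]ethan-1-ol | ClC[C@H](O)c1cc(OCOC)c2OC(C)(C)[C@@H](OCOC)Cc2c1 | intermediate
12 | (3S)-3,8-bis(methoxymethoxy)-2,2-dimethyl-6-[(2R)-oxiran-2-yl]-3,4-dihydro-2H-chromene | C1O[C@@H]1c1cc(OCOC)c2OC(C)(C)[C@@H](OCOC)Cc2c1 | intermediate
13 | 2-fluoro-4-hydroxybenzaldehyde | O=Cc1ccc(O)cc1F | starting material
14 | 4-(1,3-dithian-2-yl)-3-fluorophenol | Oc1ccc(C2SCCCS2)c(F)c1 | intermediate
15 | 2-[2-fluoro-4-(methoxymethoxy)phenyl]-1,3-dithiane | COCOc1ccc(C2SCCCS2)c(F)c1 | intermediate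
16 | 2-[2-fluoro-4-(methoxymethoxy)phenyl]-2-lithio-1,3-dithiane | [Li]C1(SCCCS1)c1ccc(OCOC)cc1F | intermediate
17 | lithium (1S)-1-[(3S)-3,8-bis(methoxymethoxy)-2,2-dimethyl-3,4-dihydro-2H-chromen-6-yl]-2-{2-[2-fluoro-4-(methoxymethoxy)phenyl]-1,3-dithian-2-yl}ethan-1-olate | [Li+].[O-][C@@H](CC1(SCCCS1)c1ccc(OCOC)cc1F)c1cc(OCOC)c2OC(C)(C)[C@@H](OCOC)Cc2c1 | intermediate
18 | lithium (1S)-1-[(3S)-3,8-bis(methoxymethoxy)-2,2-dimethyl-3,4-dihydro-2H-chromen-6-yl]-2-{2-[4-(methoxymethoxy)-2,3-didehydrophenyl]-1,3-dithian-2-yl}ethan-1-olate (aryne C8≡C8a) | [Li+].[O-][C@@H](CC1(SCCCS1)C1=CC=C(OCOC)C#C1)c1cc(OCOC)c2OC(C)(C)[C@@H](OCOC)Cc2c1 | intermediate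
19 | (2S)-2-[(3S)-3,8-bis(methoxymethoxy)-2,2-dimethyl-3,4-dihydro-2H-chromen-6-yl]-7-(methoxymethoxy)-2,3-dihydrospiro[chromene-4,2'-[1,3]dithiane] | CC1(C)Oc2c(OCOC)cc([C@@H]3CC4(SCCCS4)c4ccc(OCOC)cc4O3)cc2C[C@@H]1OCOC | intermediate
20 | (2S)-2-[(3S)-3,8-bis(methoxymethoxy)-2,2-dimethyl-3,4-dihydro-2H-chromen-6-yl]-7-(methoxymethoxy)-2,3-dihydro-4H-chromen-4-one | CC1(C)Oc2c(OCOC)cc([C@@H]3CC(=O)c4ccc(OCOC)cc4O3)cc2C[C@@H]1OCOC | intermediate
21 | (2S)-2-[(3S)-3,8-dihydroxy-2,2-dimethyl-3,4-dihydro-2H-chromen-6-yl]-7-hydroxy-2,3-dihydro-4H-chromen-4-one | CC1(C)Oc2c(O)cc([C@@H]3CC(=O)c4ccc(O)cc4O3)cc2C[C@@H]1O | target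

**Step count**

Total step count: 13. Longest linear sequence: 11 steps (steps 1–8, 11, 12, 13); steps 9–10 form the short branch.

**Steps most likely to fail**

1. Step 11 (proposed new method). Possible failures are attack of the dithiane anion at the benzylic carbon of the electron-rich oxirane, lithium-induced rearrangement of the oxirane, early lithiation at C8 during dithiane deprotonation, and capture of the aryne by the amide base instead of the alkoxide. The fallback sets out from compound 8 and comes back at compound 20; it forms the same two bonds of ring C by established chemistry at the flavone oxidation level. Commercial methyl 2-fluoro-4-hydroxybenzoate F1 is protected (MOMCl, iPr2NEt) to methyl 2-fluoro-4-(methoxymethoxy)benzoate F2. The lithium enolate of 8 (LiHMDS, THF, −78 → 0 °C) is acylated by F2 in a Claisen condensation to the 1,3-diketone F3. On heating with K2CO3 in DMF the enolate oxygen of F3 displaces the ortho fluorine (intramolecular SNAr, activated by the ortho carbonyl) to give the flavone F4. Asymmetric hydrogenation of the C2=C3 bond of F4 follows, with Ru(cod)(2-methylallyl)2 and a chiral N-heterocyclic carbene ligand (from an enantiopure N,N'-bis(1-arylethyl)imidazolinium tetrafluoroborate and KOtBu; the ligand enantiomer that leads to the (2S) series), under H2 pressure in toluene. It should set C2 under catalyst control and give mainly the over-reduced (2S,4S)-flavan-4-ol F5. Dess–Martin periodinane (CH2Cl2, rt) re-oxidises C4 to give 20.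

2. Step 8. The para oxygen of ring B makes the benzylic C–O bond of the chlorohydrin and of the oxirane prone to ionisation, which could erode the configuration at the future C2 or cause rearrangement to an arylacetaldehyde during closure and isolation. The fallback sets out from compound 10 and comes back at compound 19; it replaces epoxide opening by SN2 alkylation of a protected halohydrin. The transfer hydrogenation is run as in step 8 but without the base treatment, and chlorohydrin 11 is isolated. It is silylated (TBSOTf, 2,6-lutidine, CH2Cl2, −78 °C) to the silyl ether F6 and converted by Finkelstein exchange (NaI, butanone, 80 °C) into the iodide F7. Lithiated dithiane 16 (from 15 and n-BuLi, THF/DMPU, −78 → −20 °C) is alkylated by F7 to the silyl ether F8. TBAF (THF, rt) then gives the free alcohol F9. LiTMP (3 equiv, THF, −78 °C → rt) closes ring C of F9 through the same aryne, as a separate benzyne cyclisation, to give 19.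

3. Step 5. The hydrogenation may not stop at the epoxide: the aryl ketone could be reduced, or the C3–O bond could be cleaved as well. The fallback sets out from compound 6 and comes back at compound 7; it replaces hydrogenolysis by a polar opening and a radical reduction. MgBr2·OEt2 (Et2O, 0 °C) opens the epoxide at the benzylic C4 with inversion to give the trans-bromohydrin F10. Bu3SnH with AIBN (toluene, 80 °C) then removes the benzylic bromine by a radical chain that leaves the ketone and C3 untouched, giving 7.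

**Further compounds**

F1 | step 11 | methyl 2-fluoro-4-hydroxybenzoate | COC(=O)c1ccc(O)cc1F
F2 | step 11 | methyl 2-fluoro-4-(methoxymethoxy)benzoate | COCOc1ccc(C(=O)OC)c(F)c1
F3 | step 11 | 1-[(3S)-3,8-bis(methoxymethoxy)-2,2-dimethyl-3,4-dihydro-2H-chromen-6-yl]-3-[2-fluoro-4-(methoxymethoxy)phenyl]propane-1,3-dione | CC1(C)Oc2c(OCOC)cc(C(=O)CC(=O)c3ccc(OCOC)cc3F)cc2C[C@@H]1OCOC
F4 | step 11 | 2-[(3S)-3,8-bis(methoxymethoxy)-2,2-dimethyl-3,4-dihydro-2H-chromen-6-yl]-7-(methoxymethoxy)-4H-chromen-4-one | CC1(C)Oc2c(OCOC)cc(C3=CC(=O)c4ccc(OCOC)cc4O3)cc2C[C@@H]1OCOC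
F5 | step 11 | (2S,4S)-2-[(3S)-3,8-bis(methoxymethoxy)-2,2-dimethyl-3,4-dihydro-2H-chromen-6-yl]-7-(methoxymethoxy)-3,4-dihydro-2H-chromen-4-ol | CC1(C)Oc2c(OCOC)cc([C@@H]3C[C@H](O)c4ccc(OCOC)cc4O3)cc2C[C@@H]1OCOC
F6 | step 8 | tert-butyl{(1R)-2-chloro-1-[(3S)-3,8-bis(methoxymethoxy)-2,2-dimethyl-3,4-dihydro-2H-chromen-6-yl]ethoxy}dimethylsilane | ClC[C@H](O[Si](C)(C)C(C)(C)C)c1cc(OCOC)c2OC(C)(C)[C@@H](OCOC)Cc2c1
F7 | step 8 | tert-butyl{(1R)-2-iodo-1-[(3S)-3,8-bis(methoxymethoxy)-2,2-dimethyl-3,4-dihydro-2H-chromen-6-yl]ethoxy}dimethylsilane | IC[C@H](O[Si](C)(C)C(C)(C)C)c1cc(OCOC)c2OC(C)(C)[C@@H](OCOC)Cc2c1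
F8 | step 8 | tert-butyl{(1S)-1-[(3S)-3,8-bis(methoxymethoxy)-2,2-dimethyl-3,4-dihydro-2H-chromen-6-yl]-2-{2-[2-fluoro-4-(methoxymethoxy)phenyl]-1,3-dithian-2-yl}ethoxy}dimethylsilane | CC(C)(C)[Si](C)(C)O[C@@H](CC1(SCCCS1)c1ccc(OCOC)cc1F)c1cc(OCOC)c2OC(C)(C)[C@@H](OCOC)Cc2c1
F9 | step 8 | (1S)-1-[(3S)-3,8-bis(methoxymethoxy)-2,2-dimethyl-3,4-dihydro-2H-chromen-6-yl]-2-{2-[2-fluoro-4-(methoxymethoxy)phenyl]-1,3-dithian-2-yl}ethan-1-ol | O[C@@H](CC1(SCCCS1)c1ccc(OCOC)cc1F)c1cc(OCOC)c2OC(C)(C)[C@@H](OCOC)Cc2c1
F10 | step 5 | 1-[(3R,4R)-4-bromo-3-hydroxy-8-(methoxymethoxy)-2,2-dimethyl-3,4-dihydro-2H-chromen-6-yl]ethan-1-one | CC(=O)c1cc(OCOC)c2OC(C)(C)[C@@H](O)[C@H](Br)c2c1
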